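**Retrosynthetic overview**

- The target is methyl (13S)-6β-acetoxy-8α-hydroxylabdan-15-oate (labdane numbering: ring A = C1–C5, C10; ring B = C5–C10; side chain C11–C16; C17 on C8; C20 on C10). The plan rests on one feature: the oxygen-bearing C6 is bonded to ring A carbon C5 and C9 to the quaternary C10, so a C5=C10 alkene in ring A and a two-carbon ketene unit C6–C9 can deliver both bonds in one [2+2] event.
- Backwards: acetate and 6β-OH/8α-OH ⇐ 7α,8α-epoxy-6-ketone ⇐ trans-fused 7-en-6-one; ring B ⇐ [1,3] shift of a cyclobutanolate (C6 moves from C9 to C7 of an isopropenyl group on C9); cyclobutanone ⇐ keteniminium + 1,3,3-trimethylcyclohexene.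
- The keteniminium precursor is the (2S,5S)-2,5-dimethylpyrrolidine amide obtained by α-alkylating the senecioyl amide with the iodo ester made from methyl hydrogen (R)-3-methylglutarate, which carries C13.
- Ring order: ring A is bought (2,2,6-trimethylcyclohexanone), the cyclobutane is closed in step 7, and ring B grows out of it in step 9. C10 is set in step 7; C5, C9, C8 and C6 are then set relative to it in steps 12–17.

Key step: step 7

Assumption: the (2S,5S)-auxiliary is taken to open the alkene face that gives the 10S configuration of the cycloadduct; if the sense proved opposite, the (2R,5R)-amine would be used and nothing else changes.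

**Route**

Step 1
Reactants: 1 methyl hydrogen (R)-3-methylglutarate
Product: 3 (4S)-4-methyloxan-2-one, via hydroxy acid 2 (not isolated)
Conditions: LiBH4, THF, 0 °C → rt; then 2 M HCl, rt
Reagents that add atoms: none
Why: Chemoselective ester reduction followed by lactonisation: LiBH4 reduces the ester while the lithium carboxylate is inert, and acid closes the δ-hydroxy acid; the stereocentre is untouched and its descriptor changes from R to S only because the priorities of the two arms swap.

Step 2
Reactants: 3 (4S)-4-methyloxan-2-one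
Product: 6 methyl (3R)-5-iodo-3-methylpentanoate, via silyl ester 4 (not isolated), via iodo acid 5 (not isolated)
Conditions: Me3SiCl, NaI, MeCN, 60 °C; then MeOH, rt
Reagents that add atoms: sodium iodide [Na+].[I-]; methanol CO
Why: Lactone cleavage with iodotrimethylsilane made in the flask (SN2 attack of iodide at the O–CH2 carbon) gives the silyl ester, which methanol and the HI formed convert through the acid into the methyl ester (Fischer esterification), the stereocentre not being involved.

Step 3
Reactants: 7 3-methylbut-2-enoyl chloride; 8 (2S,5S)-2,5-dimethylpyrrolidine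
Product: 9 1-[(2S,5S)-2,5-dimethylpyrrolidin-1-yl]-3-methylbut-2-en-1-one
Conditions: 2 M NaOH, CH2Cl2, 0 °C
Reagents that add atoms: none
Why: Schotten–Baumann N-acylation; the two-phase hydroxide conditions avoid the amine-induced vinylketene pathway that would scramble the double-bond position.

Step 4
Reactants: 9 1-[(2S,5S)-2,5-dimethylpyrrolidin-1-yl]-3-methylbut-2-en-1-one; 6 methyl (3R)-5-iodo-3-methylpentanoate
Product: 11 methyl (3S,6RS)-6-[(2S,5S)-2,5-dimethylpyrrolidine-1-carbonyl]-3,7-dimethyloct-7-enoate, via lithium dienolate 10 (not isolated)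
Conditions: LiN(iPr)2 (commercial solution), THF–DMPU, −78 °C; then 6, −78 → −40 °C
Reagents that add atoms: none
Why: Deconjugative α-alkylation of a senecioyl amide: γ-deprotonation gives the dienolate, which the primary iodide alkylates at the α-carbon faster than the enolate attacks the methyl ester at low temperature; the new α-centre forms as a mixture that becomes sp2 in step 7.

Step 5
Reactants: 12 2,2,6-trimethylcyclohexanone
Product: 14 2,6,6-trimethylcyclohex-1-en-1-yl trifluoromethanesulfonate, via lithium enolate 13 (not isolated)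
Conditions: LiN(iPr)2 (commercial solution), THF, −78 → 0 °C; then PhNTf2, 0 °C → rt; aq. NH4Cl
Reagents that add atoms: N-phenylbis(trifluoromethanesulfonimide) O=S(=O)(N(c1ccccc1)S(=O)(=O)C(F)(F)F)C(F)(F)F
Why: Enol triflate formation: the methine C–H is the only enolisable position, so a single tetrasubstituted enolate forms and is O-sulfonylated.

Step 6
Reactants: 14 2,6,6-trimethylcyclohex-1-en-1-yl trifluoromethanesulfonate
Product: 15 1,3,3-trimethylcyclohexene
Conditions: Pd(OAc)2 (2 mol%), PPh3 (4 mol%), HCO2H, nBu3N, DMF, 60 °C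
Reagents that add atoms: none
Why: Palladium-catalysed formate reduction of a vinyl triflate (oxidative addition to zerovalent palladium, decarboxylation of formate to the hydride, reductive elimination) fixes the double bond where the enolate was; this is preferred to a tosylhydrazone route, which would need deprotonation of a hindered methine, and to alcohol dehydration, which would rearrange.

Step 7
Reactants: 11 methyl (3S,6RS)-6-[(2S,5S)-2,5-dimethylpyrrolidine-1-carbonyl]-3,7-dimethyloct-7-enoate; 15 1,3,3-trimethylcyclohexene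
Product: 18 methyl (3S)-3-methyl-5-[(1S,6R,8R)-1,5,5-trimethyl-7-oxo-8-(prop-1-en-2-yl)bicyclo[4.2.0]octan-8-yl]pentanoate, via keteniminium triflate 16 (not isolated), via cyclobutaniminium triflate 17 (not isolated)
Conditions: Tf2O, 2,6-di-tert-butylpyridine, 15 (5 equiv), ClCH2CH2Cl, −20 → 80 °C; then H2O, NaHCO3, 60 °C
Reagents that add atoms: water O
Why: Tf2O O-sulfonylates the amide and the hindered pyridine removes the allylic C9–H, so that loss of triflate gives vinylketeniminium 16, whose sp carbon C6 is attacked by the ring A alkene at its CH carbon C5 (tertiary cation developing at C10) before the enamine carbon C9 closes on C10. The closest known reaction is the keteniminium–alkene [2+2] cycloaddition of α,α-disubstituted amides, including those of C2-symmetric 2,5-dimethylpyrrolidine. The cyclobutane C5–C6–C9–C10 is closed in this stepwise polar [2+2] mode with both new bonds on one alkene face, so its fusion to ring A can only be cis. C5 and C10 are set together by that suprafacial addition and their absolute sense by the pyrrolidine methyl groups, which flank the two lobes of the C=N π* orbital and leave one alkene face open; C9 is set by which of its substituents turns toward ring A (drawn as one epimer) and is erased in step 9. The step needs regioselectivity (tertiary versus secondary cation), four- rather than six-membered closure through C7 (the alkene approaches past the unbranched CH2 arm, which places the isopropenyl group trans to C5 on the enamine) and face selectivity (auxiliary); an excess of the volatile alkene offsets its hindrance, and water then hydrolyses iminium 17 to ketone 18.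

Step 8
Reactants: 18 methyl (3S)-3-methyl-5-[(1S,6R,8R)-1,5,5-trimethyl-7-oxo-8-(prop-1-en-2-yl)bicyclo[4.2.0]octan-8-yl]pentanoate
Product: 20 (3S)-5-[(1S,6R,7RS,8R)-7-hydroxy-1,5,5-trimethyl-8-(prop-1-en-2-yl)bicyclo[4.2.0]octan-8-yl]-3-methylpentanoic acid, via cyclobutanol ester 19 (not isolated)
Conditions: NaBH4, MeOH, 0 °C; then LiOH, H2O–THF, rt; HCl to pH 3
Reagents that add atoms: lithium hydroxide [Li+].[OH-]
Why: Borohydride reduction of the strained ketone followed by saponification in the same flask, because a methyl ester would not survive the potassium alkoxide of step 9 (transesterification, Claisen condensation); C6 forms as an epimer mixture, which is of no consequence since the C6–C9 bond is broken next.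

Step 9
Reactants: 20 (3S)-5-[(1S,6R,7RS,8R)-7-hydroxy-1,5,5-trimethyl-8-(prop-1-en-2-yl)bicyclo[4.2.0]octan-8-yl]-3-methylpentanoic acid
Product: 22 (13S)-6ξ-hydroxy-5-epi-labd-8-en-15-oic acid (5β-H, cis-fused), via dipotassium salt 21 (not isolated)
Conditions: KH (3 equiv), 18-crown-6, THF, 0 °C → rt; HCl to pH 3
Reagents that add atoms: none
Why: Alkoxide-accelerated [1,3] shift of a 2-vinylcyclobutanol (anionic vinylcyclobutane-to-cyclohexene rearrangement): the C6–C9 bond β to the alkoxide breaks with release of ring strain to an aldehyde and an allyl anion, which recloses at C7 to give ring B with the C8=C9 double bond; the carboxylate is inert and C10 is not touched.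

Step 10
Reactants: 22 (13S)-6ξ-hydroxy-5-epi-labd-8-en-15-oic acid
Product: 23 methyl (13S)-6ξ-hydroxy-5-epi-labd-8-en-15-oate
Conditions: MeI, K2CO3, DMF, rt
Reagents that add atoms: iodomethane CI
Why: Carboxylate O-alkylation (SN2); carbonate does not deprotonate the secondary alcohol, so only the ester forms.

Step 11
Reactants: 23 methyl (13S)-6ξ-hydroxy-5-epi-labd-8-en-15-oate
Product: 24 methyl (13S)-6-oxo-5-epi-labd-8-en-15-oate
Conditions: Dess–Martin periodinane, NaHCO3, CH2Cl2, 0 °C → rt
Reagents that add atoms: none
Why: Dess–Martin oxidation of the secondary alcohol under buffered, non-enolising conditions; both C6 epimers converge on one β,γ-unsaturated ketone.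

Step 12
Reactants: 24 methyl (13S)-6-oxo-5-epi-labd-8-en-15-oate
Product: 26 methyl (13S)-6-oxolabd-7-en-15-oate (trans-fused; both C9 epimers), via cis-fused enone 25 (not isolated)
Conditions: NaOMe, MeOH, reflux
Reagents that add atoms: none
Why: Base-mediated enolisation under thermodynamic control: the double bond moves into conjugation through the dienolate and C5 then equilibrates through its enolate to the trans fusion (5α-H), which lacks the extra syn-axial contacts of either cis-decalin conformer. C9 is deliberately not relied on here, since a pseudo-axial chain (free of allylic strain with C17) may well be the more stable epimer; methoxide in methanol leaves the methyl ester unchanged.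

Step 13
Reactants: 26 methyl (13S)-6-oxolabd-7-en-15-oate (trans-fused; both C9 epimers)
Product: 27 methyl (13S)-6-acetoxylabda-6,8-dien-15-oate
Conditions: isopropenyl acetate, TsOH·H2O (cat.), reflux
Reagents that add atoms: isopropenyl acetate CC(=C)OC(C)=O
Why: Acid-catalysed enol acetylation under equilibrating conditions gives the linear dienyl acetate with the more substituted C8=C9 bond (as 4-en-3-ones give 3,5-dienyl acetates); C9 becomes sp2, so both epimers converge, and C5 keeps the trans fusion.

Step 14
Reactants: 27 methyl (13S)-6-acetoxylabda-6,8-dien-15-oate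
Product: 29 methyl (13S)-6-oxolabd-7-en-15-oate (5α-H and 9α-H), via trans-fused 8-en-6-one 28 (not isolated)
Conditions: K2CO3 (0.3 equiv), MeOH, 0 °C → rt
Reagents that add atoms: none
Why: Deconjugation–reconjugation under kinetic control: methanolysis of the enol ester frees the dienolate, which is protonated first at C7 to the β,γ-enone 28; under the same mild base this conjugates by protonation of C9 on the α-face, axial and anti to the axial C20 methyl on C10, which sets 9α-H with the chain equatorial. The reaction is stopped at full conversion, before the weakly acidic C9–H of the product can exchange.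

Step 15
Reactants: 29 methyl (13S)-6-oxolabd-7-en-15-oate (5α-H and 9α-H)
Product: 30 methyl (13S)-7α,8α-epoxy-6-oxolabdan-15-oate
Conditions: tBuOOH (in decane), benzyltrimethylammonium hydroxide (cat.), toluene, 0 °C → rt
Reagents that add atoms: tert-butyl hydroperoxide CC(C)(C)OO
Why: Weitz–Scheffer nucleophilic epoxidation: the peroxide anion adds to C8 on the α-face, away from the syn-axial C20 methyl, and the enolate closes the oxirane, which fixes C8 (O α, CH3 β); the non-aqueous medium spares the methyl ester, and the weakly basic peroxide anion does not epimerise C9.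

Step 16
Reactants: 30 methyl (13S)-7α,8α-epoxy-6-oxolabdan-15-oate
Product: 31 methyl (13S)-8α-hydroxy-6-oxolabdan-15-oate
Conditions: SmI2, THF–MeOH, −90 °C
Reagents that add atoms: none
Why: Reductive opening of an α,β-epoxy ketone: two-electron reduction at the carbonyl expels the α-oxygen (C7–O cleavage) and methanol protonates the samarium enolate, so the C8–O bond and with it the 8α-OH/8β-CH3 configuration are kept.

Step 17
Reactants: 31 methyl (13S)-8α-hydroxy-6-oxolabdan-15-oate
Product: 32 methyl (13S)-6β,8α-dihydroxylabdan-15-oate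
Conditions: NaBH4, MeOH, −20 → 0 °C
Reagents that add atoms: none
Why: Substrate-controlled ketone reduction: the β-face of C6 is closed by the two syn-axial methyl groups on C10 and C4, so hydride enters from the α-face and gives the axial 6β-alcohol. A hydroxyl-directed triacetoxyborohydride reduction is not used because the equatorial 8α-OH lies anti to C6 and cannot deliver hydride.

Step 18
Reactants: 32 methyl (13S)-6β,8α-dihydroxylabdan-15-oate
Product: 33 methyl (13S)-6β-acetoxy-8α-hydroxylabdan-15-oate
Conditions: Ac2O, pyridine, 4-(dimethylamino)pyridine (cat.), rt → 40 °C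
Reagents that add atoms: acetic anhydride CC(=O)OC(C)=O
Why: Nucleophile-catalysed acetylation of the secondary 6β-hydroxyl; the tertiary 8α-hydroxyl does not react under these conditions.

**Compound list**

1 | methyl hydrogen (R)-3-methylglutarate [(3R)-5-methoxy-3-methyl-5-oxopentanoic acid] | OC(=O)C[C@@H](C)CC(=O)OC | starting material
2 | (3S)-5-hydroxy-3-methylpentanoic acid | OC(=O)C[C@@H](C)CCO | intermediate
3 | (4S)-4-methyloxan-2-one | O=C1C[C@@H](C)CCO1 | intermediate
4 | trimethylsilyl (3R)-5-iodo-3-methylpentanoate | C[Si](C)(C)OC(=O)C[C@@H](C)CCI | intermediate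
5 | (3R)-5-iodo-3-methylpentanoic acid | OC(=O)C[C@@H](C)CCI | intermediate
6 | methyl (3R)-5-iodo-3-methylpentanoate | COC(=O)C[C@@H](C)CCI | intermediate
7 | 3-methylbut-2-enoyl chloride | CC(C)=CC(=O)Cl | starting material
8 | (2S,5S)-2,5-dimethylpyrrolidine | C[C@H]1CC[C@H](C)N1 | starting material
9 | 1-[(2S,5S)-2,5-dimethylpyrrolidin-1-yl]-3-methylbut-2-en-1-one | CC(C)=CC(=O)N1[C@@H](C)CC[C@@H]1C | intermediate
10 | lithium 1-[(2S,5S)-2,5-dimethylpyrrolidin-1-yl]-3-methylbuta-1,3-dien-1-olate | C=C(C)C=C(O[Li])N1[C@@H](C)CC[C@@H]1C | intermediate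
11 | methyl (3S,6RS)-6-[(2S,5S)-2,5-dimethylpyrrolidine-1-carbonyl]-3,7-dimethyloct-7-enoate | C=C(C)C(CC[C@H](C)CC(=O)OC)C(=O)N1[C@@H](C)CC[C@@H]1C | intermediate
12 | 2,2,6-trimethylcyclohexanone (racemic) | CC1CCCC(C)(C)C1=O | starting material
13 | lithium 2,6,6-trimethylcyclohex-1-en-1-olate | CC1=C(O[Li])C(C)(C)CCC1 | intermediate
14 | 2,6,6-trimethylcyclohex-1-en-1-yl trifluoromethanesulfonate | CC1=C(OS(=O)(=O)C(F)(F)F)C(C)(C)CCC1 | intermediate
15 | 1,3,3-trimethylcyclohexene | CC1=CC(C)(C)CCC1 | intermediate
16 | (2S,5S)-1-[(5S)-7-methoxy-5-methyl-7-oxo-2-(prop-1-en-2-yl)hept-1-en-1-ylidene]-2,5-dimethylpyrrolidin-1-ium trifluoromethanesulfonate | C=C(C)C(CC[C@H](C)CC(=O)OC)=C=[N+]1[C@@H](C)CC[C@@H]1C.[O-]S(=O)(=O)C(F)(F)F | intermediate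
17 | (2S,5S)-1-[(1S,6R,8R)-8-[(3S)-5-methoxy-3-methyl-5-oxopentyl]-1,5,5-trimethyl-8-(prop-1-en-2-yl)bicyclo[4.2.0]octan-7-ylidene]-2,5-dimethylpyrrolidin-1-ium trifluoromethanesulfonate | C=C(C)[C@]1(CC[C@H](C)CC(=O)OC)[C@@]2(C)CCCC(C)(C)[C@H]2C1=[N+]3[C@@H](C)CC[C@@H]3C.[O-]S(=O)(=O)C(F)(F)F | intermediate
18 | methyl (3S)-3-methyl-5-[(1S,6R,8R)-1,5,5-trimethyl-7-oxo-8-(prop-1-en-2-yl)bicyclo[4.2.0]octan-8-yl]pentanoate (cis-fused; C9 shown as one epimer) | C=C(C)[C@]1(CC[C@H](C)CC(=O)OC)[C@@]2(C)CCCC(C)(C)[C@H]2C1=O | intermediate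
19 | methyl (3S)-5-[(1S,6R,7RS,8R)-7-hydroxy-1,5,5-trimethyl-8-(prop-1-en-2-yl)bicyclo[4.2.0]octan-8-yl]-3-methylpentanoate | C=C(C)[C@]1(CC[C@H](C)CC(=O)OC)[C@@]2(C)CCCC(C)(C)[C@H]2C1O | intermediate
20 | (3S)-5-[(1S,6R,7RS,8R)-7-hydroxy-1,5,5-trimethyl-8-(prop-1-en-2-yl)bicyclo[4.2.0]octan-8-yl]-3-methylpentanoic acid | C=C(C)[C@]1(CC[C@H](C)CC(O)=O)[C@@]2(C)CCCC(C)(C)[C@H]2C1O | intermediate
21 | dipotassium salt of 20 (carboxylate and cyclobutanolate) | C=C(C)[C@]1(CC[C@H](C)CC([O-])=O)[C@@]2(C)CCCC(C)(C)[C@H]2C1[O-].[K+].[K+] | intermediate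
22 | (13S)-6ξ-hydroxy-5-epi-labd-8-en-15-oic acid (5β-H, 10β-CH3, cis-fused) | OC(=O)C[C@@H](C)CCC1=C(C)CC(O)[C@@H]2C(C)(C)CCC[C@]12C | intermediate
23 | methyl (13S)-6ξ-hydroxy-5-epi-labd-8-en-15-oate | COC(=O)C[C@@H](C)CCC1=C(C)CC(O)[C@@H]2C(C)(C)CCC[C@]12C | intermediate
24 | methyl (13S)-6-oxo-5-epi-labd-8-en-15-oate (cis-fused) | COC(=O)C[C@@H](C)CCC1=C(C)CC(=O)[C@@H]2C(C)(C)CCC[C@]12C | intermediate
25 | methyl (13S)-6-oxo-5-epi-labd-7-en-15-oate (cis-fused; C9 epimers) | COC(=O)C[C@@H](C)CCC1[C@@]2(C)CCCC(C)(C)[C@H]2C(=O)C=C1C | intermediate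
26 | methyl (13S,9RS)-6-oxolabd-7-en-15-oate (trans-fused, 5α-H; C9 epimers) | COC(=O)C[C@@H](C)CCC1[C@@]2(C)CCCC(C)(C)[C@@H]2C(=O)C=C1C | intermediate
27 | methyl (13S)-6-acetoxylabda-6,8-dien-15-oate (5α-H) | COC(=O)C[C@@H](C)CCC1=C(C)C=C(OC(C)=O)[C@H]2C(C)(C)CCC[C@]12C | intermediate
28 | methyl (13S)-6-oxolabd-8-en-15-oate (trans-fused, 5α-H) | COC(=O)C[C@@H](C)CCC1=C(C)CC(=O)[C@H]2C(C)(C)CCC[C@]12C | intermediate
29 | methyl (13S)-6-oxolabd-7-en-15-oate (5α-H, 9α-H, 10β-CH3) | COC(=O)C[C@@H](C)CC[C@@H]1[C@@]2(C)CCCC(C)(C)[C@@H]2C(=O)C=C1C | intermediate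
30 | methyl (13S)-7α,8α-epoxy-6-oxolabdan-15-oate | COC(=O)C[C@@H](C)CC[C@@H]1[C@@]2(C)CCCC(C)(C)[C@@H]2C(=O)[C@H]3O[C@@]13C | intermediate
31 | methyl (13S)-8α-hydroxy-6-oxolabdan-15-oate | COC(=O)C[C@@H](C)CC[C@@H]1[C@@]2(C)CCCC(C)(C)[C@@H]2C(=O)C[C@@]1(C)O | intermediate
32 | methyl (13S)-6β,8α-dihydroxylabdan-15-oate | COC(=O)C[C@@H](C)CC[C@@H]1[C@@]2(C)CCCC(C)(C)[C@@H]2[C@H](O)C[C@@]1(C)O | intermediate
33 | methyl (13S)-6β-acetoxy-8α-hydroxylabdan-15-oate = methyl (3S)-5-[(1R,2R,4R,4aS,8aS)-4-acetoxy-2-hydroxy-2,5,5,8a-tetramethyldecahydronaphthalen-1-yl]-3-methylpentanoate | COC(=O)C[C@@H](C)CC[C@@H]1[C@@]2(C)CCCC(C)(C)[C@@H]2[C@H](OC(C)=O)C[C@@]1(C)O | target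

**Step count and risks**

Total step count: 18. Longest linear sequence: 15 steps (1, 2, 4, 7, then 8–18).

Steps most likely to fail:

1. Step 7 (key cycloaddition). The fully substituted keteniminium carbon C9 must bond to the methyl-bearing alkene carbon C10 beside a neopentyl position. If that closure is slow, proton loss from the C10 cation (ene-type acylation) or simple hydrolysis back to the amide could take over; closure through C7 to a six-membered ring and weak face discrimination are further possibilities. The fallback sets out from 8 and 15 and comes back at 18. Amine 8 is acetylated (AcCl, Et3N) to 1-[(2S,5S)-2,5-dimethylpyrrolidin-1-yl]ethan-1-one F1. Its unsubstituted, far less hindered keteniminium (same Tf2O protocol, then water) should add to 15 with the same regiochemistry to give (1R,6R)-1,5,5-trimethylbicyclo[4.2.0]octan-7-one F2, in which C9 is still a CH2 group. LiN(iPr)2 and acetone give the aldol (1S,6R,8RS)-8-(2-hydroxypropan-2-yl)-1,5,5-trimethylbicyclo[4.2.0]octan-7-one F3, and TsOH dehydration gives (1S,6R)-1,5,5-trimethyl-8-(propan-2-ylidene)bicyclo[4.2.0]octan-7-one F4. γ-Deprotonation of F4 with KN(SiMe3)2 in THF–DMPU and alkylation of the dienolate at C9 with iodide 6 (deconjugative α-alkylation, as with pulegone) then gives 18.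

2. Step 9 (alkoxide [1,3] shift). After the C6–C9 bond has broken, proton transfer to the allyl anion may outrun reclosure at C7 and leave a ring-opened aldehyde, and poor solubility of the dianion may stall the shift. The fallback sets out from 19 (isolated by leaving out the LiOH stage of step 8) and comes back at 23. The same bond is broken by alkoxy-radical β-fragmentation (PhI(OAc)2, I2, hν, cyclohexane): the C6 alkoxy radical opens to the aldehyde and the allyl radical is trapped by iodine at its primary end C7, giving methyl (3S)-6-[(1S,2R)-2-formyl-1,3,3-trimethylcyclohexyl]-8-iodo-3,7-dimethyloct-6-enoate F5. An intramolecular Barbier allylation with SmI2 in THF then joins C7 to the aldehyde carbon C6, six-membered closure being preferred over return to the four-membered ring, to give 23 directly; steps 9 and 10 are no longer needed.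

3. Step 14 (kinetic protonation of C9). Protonation of C9 may not be face-selective enough, or the product may epimerise at C9 under the base, so that a C9 mixture is carried forward. The fallback sets out from 27 and comes back at 32. NaBH4 in MeOH cleaves the enol acetate and reduces the β,γ-enone as it forms (the classical dienyl acetate to homoallylic alcohol reduction), hydride entering C6 from the α-face, to give methyl (13S)-6β-hydroxylabd-8-en-15-oate F6. BH3·THF (0 °C → rt, where aliphatic esters react slowly) then adds syn across the tetrasubstituted C8=C9 bond from the α-face with boron on the less hindered C8, and NaBO3·4H2O oxidation gives diol 32 with 8α-OH and 9α-H set together; steps 14–17 are bypassed.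

Further compounds
F1 | step 7 | 1-[(2S,5S)-2,5-dimethylpyrrolidin-1-yl]ethan-1-one | CC(=O)N1[C@@H](C)CC[C@@H]1C
F2 | step 7 | (1R,6R)-1,5,5-trimethylbicyclo[4.2.0]octan-7-one | C1[C@@]2(C)CCCC(C)(C)[C@H]2C1=O
F3 | step 7 | (1S,6R,8RS)-8-(2-hydroxypropan-2-yl)-1,5,5-trimethylbicyclo[4.2.0]octan-7-one | CC(C)(O)C1[C@@]2(C)CCCC(C)(C)[C@H]2C1=O
F4 | step 7 | (1S,6R)-1,5,5-trimethyl-8-(propan-2-ylidene)bicyclo[4.2.0]octan-7-one | CC(C)=C1[C@@]2(C)CCCC(C)(C)[C@H]2C1=O
F5 | step 9 | methyl (3S)-6-[(1S,2R)-2-formyl-1,3,3-trimethylcyclohexyl]-8-iodo-3,7-dimethyloct-6-enoate | COC(=O)C[C@@H](C)CCC(=C(C)CI)[C@@]1(C)CCCC(C)(C)[C@H]1C=O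
F6 | step 14 | methyl (13S)-6β-hydroxylabd-8-en-15-oate | COC(=O)C[C@@H](C)CCC1=C(C)C[C@@H](O)[C@H]2C(C)(C)CCC[C@]12C
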